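Compound numbers are those of the steps and of the compound list. Flavanone atoms are O1, C2, C3, C4, C4a, C5–C8, C8a (rings A, C, B); flavone atoms carry the suffix f (rings D, F, E).

## Analysis of the target

The target is a 3→8f-linked flavanone–flavone dimer. A naringenin unit (rings A, C, B) is bonded through C3 to C8f of an apigenin unit (rings D, F, E), and the O7f phenol is esterified as a hydrogen sulfate. Ring C carries two stereocentres, C2 (R) and C3 (S). The ring B aryl group on C2 and the ring D aryl group on C3 are trans, which is the diequatorial and thermodynamically preferred arrangement. Both centres are labile: C3–H is benzylic and α to the C4 ketone, and the O1–C2 bond can open by retro-oxa-Michael reaction to an achiral 2'-hydroxychalcone, so base must be kept mild once ring C is closed. The aryl sulfate monoester is acid-sensitive and polar, and it must be placed on one of six phenolic oxygens. Two of these (O5 and O5f) are chelated to carbonyl groups, but O7, O4' and O4'f are ordinary phenols like O7f. The C3–C8f bond is congested (O7f and O1f on one side, C2 and C4 on the other; slow rotation but no stable axis) and is hard to make on a finished flavone, where C6f competes with C8f. The strategy rests on ring D: a phloroglucinol in which every position differs (C5f–OH, C6f–H, C7f–O-sulfate, C8f–C3, C8af and C4af shared with pyranone ring F). It can therefore be grown onto a 2-aryl-4-pyranone by a ketene–alkyne benzannulation whose mechanism places each oxygen and the C3 carbon.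

## Retrosynthetic reasoning

**30 back to 29, 28 and 27 (O–benzyl, O7f–S and O7f–Si bonds).** The sulfate is introduced on 28, where O7f is the only phenol that is neither chelated nor benzylated, so no selectivity among ordinary phenols is needed. This requires O7f to travel under a group unlike all others, the silyl ether of 27. The last step only removes benzyl groups under neutral conditions that touch neither the sulfate nor the two stereocentres.

**27 back to 26 (O1–C2 bond).** Ring C is opened at its ether bond because the forward reaction, oxa-Michael addition of the 2'-hydroxyl to the enone, is the natural closure of flavanones. The forward step must put oxygen on one face of C2 under catalyst control; C3 then follows by protonation and settles trans. Cutting C3–C8f instead would require coupling at the crowded C8f of a finished flavone in competition with C6f.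

**26 back to 25, then to 23 and 24 (one O–benzyl bond, then the C2=C3 bond).** The bridge is divided between C2 and C3, so ring B arrives as aldehyde 24 and C3/C4 arrive with ring D. The ortho oxygen of ring A stays benzylated during the condensation (25), so the enone cannot cyclise as a racemate under the amine. It is freed afterwards under chelation control, which separates C=C formation from the stereo-defining closure.

**23 back to 20 and 21 (C4–C4a bond).** A Friedel–Crafts acylation joins ring A to C4. The arene 21 is symmetric, so any position gives the same ketone and no regiochemical question arises. Acid 20 carries C3 and C4 on C8f.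

**20 back to 18 and 17 (oxidation level of C4).** The acid comes from a two-carbon side chain that ends in a silyl-protected primary alcohol. In this form the chain is inert during ring D formation and is unmasked by acid without touching the aryl silyl ether on O7f.

**17 back to 8 and 12 (C3–C8f, C5f–C6f, C7f–C8f, C5f–C4af).** All of ring D is removed. The diazo carbon of 8 becomes C8f, its acyl carbon becomes C5f, the migrating side chain supplies C3, and alkyne 12 supplies C6f and C7f with the silyloxy group on C7f. This single step yields a flavone with C3 on C8f and three different oxygens on ring D, which the other cuts considered leave unsolved. The forward reaction has to run a Wolff shift, a [2+2] cycloaddition and two electrocyclic steps in one flask.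

**8 back to 7, then to 4 and 6 (C=N2, then the bond between the ketone carbon and the pyranone CH2).** The diazo group goes onto a methylene activated by the ketone and, vinylogously, by the pyranone. That methylene ketone arises by acylating the 6-methyl group of pyranone 4 with ester 6.

**4 back to 3, then 1 and 2; 6 from 5; 12 from 9.** The pyranone comes from cyclodehydration of triketone 3, made by aroylation of 1 with 2. Ester 6 is the silyl ether of 5. Alkyne 12 comes from 9 by oxidation of its acetylide to the ynolate and O-silylation.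

## Alternatives that were turned down

**Alternative 1: carbenoid arylation intercepted by an aldol addition.**
- Disconnection: C3–C8f and C2–C3 are both cut, so ring C is assembled from ring A diazo ketone A1, symmetric phloroglucinol triether A2 and aldehyde 24.
- Forward key step: Rh2(OAc)4 turns A1 into a rhodium carbenoid, A2 attacks it through the future C8f, and a chiral phosphoric acid steers capture of the resulting enol by 24 to give anti aldol A3. The C2 alkoxide would then displace the ring A fluoride (SNAr) to close ring C, and rings F and E would be built afterwards.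
- For it: one catalytic step makes two skeletal bonds and both stereocentres by C–C bond formation, which does not reverse as an oxa-Michael addition can. The symmetric nucleophile removes the C6f/C8f question. Three-component trapping of carbenoid-derived enols is an established reaction family.
- Against it: an acceptor-only diazo ketone gives an enol that tautomerises quickly to the plain arylation product, and carbonyl ylide formation with 24 competes. A3 is a β-hydroxy ketone open to retro-aldol cleavage under the basic SNAr conditions. Ring D is still symmetric after the key step, so its two equivalent ortho oxygens must be told apart and the chromone built late, in the presence of the base-labile C2/C3 pair, over many steps.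
- Comparison: it is stronger than the chosen route on convergence and on setting C2 and C3. It is weaker on the differentiated ring D, which the chosen route obtains in one step; the chosen route pays for this by closing ring C through a reversible C–O bond formation.

**Alternative 2: anodic para-quinone methide closure of ring C.**
- Disconnection: C2–C3, with O1–C2 already present as a 4-hydroxybenzyl aryl ether in ketone A4.
- Forward key step: anodic two-electron oxidation (carbon anode, divided cell, Bu4NPF6) of the ring B phenol of A4 gives an O1-substituted para-quinone methide. A chiral phosphoric acid directs 1,6-addition of the C3 enol to C2, closing ring C and giving A5.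
- For it: both centres are set in a C–C bond-forming event and no chemical oxidant is needed. Ring B needs no protection. A5 already carries the sulfate in protected form, so the end is a single reductive deprotection, shorter than the three steps from 27 here.
- Against it: A4 already contains the complete flavone with C3 on C8f and O7f singled out, so it presupposes a solution for ring D. The trialkoxy ring A, ring D and the enolisable ketone are oxidisable near the phenol potential. An O-aryl quinone methide is a vinylogous oxocarbenium ion at the acetal oxidation level, so solvolysis with loss of the ring A phenoxide should compete with attack of a hindered enol. Ion pairing with the chiral phosphate must operate in a concentrated supporting electrolyte.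
- Comparison: it is as strong or stronger on endgame length and on the mode of setting C2/C3. It stacks two unproven elements in one late step and leaves ring D open. The chosen route has one unproven stereochemical step with a known racemic counterpart behind it.

**Alternative 3: conjunctive coupling across a vinylboron ate complex.**
- Disconnection: C3–C4 and the C2–ring B bond, across alkenylboronate A6.
- Forward key step: aryllithium A7 adds to boron of A6. With Ni(cod)2 and a chiral diamine, the acyl–nickel species from acid chloride A8 bonds to C3 while the aryl group shifts from boron to C2, giving β-boryl ketone A9. C–B oxidation and SNAr would close ring C.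
- For it: three fragments, two C–C bonds and both stereocentres come from one catalyst-controlled step. The trans relationship follows from anti addition across an (E)-alkene and not from equilibration. The reaction family is known.
- Against it: A7 must form the ate complex in the presence of the flavone of A6, which accepts organolithiums at C2f and C4f. A 1,2-disubstituted alkenylboronate with a di-ortho-substituted aryl group on the carbon that takes the acyl group, together with the di-ortho-substituted A8, lies at or beyond the edge of the scope. A9 has an epimerisable α-centre and can lose boron by elimination. A6 again presupposes a flavone functionalised at C8f with O5f and O7f distinguished.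
- Comparison: it is stronger in principle on stereochemical rigour and convergence. The chosen route is stronger on compatibility with the functional groups present and is the only one of the four that creates the ring D pattern by mechanism.

Key step: step 7

Assumption: 29 and 30 are written as free aryl hydrogen sulfates, as the target is drawn; both would be isolated and stored as sodium salts, and the acid form released only at the end.

## Route

Step 1
Reactants: 1 acetylacetone; 2 methyl 4-(benzyloxy)benzoate
Product: 3 1-[4-(benzyloxy)phenyl]hexane-1,3,5-trione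
Conditions: NaH (4 equiv), DME, reflux; then aq HCl, 0 °C
Reagents that add atoms: none
Why: Claisen-type aroylation of a β-diketone at its terminal methyl group; with excess NaH the small equilibrium share of the 1,3-dianion reacts at the more basic terminal carbon and the reaction is driven by the doubly deprotonated triketone. The benzyl ether is inert.

Step 2
Reactants: 3 1-[4-(benzyloxy)phenyl]hexane-1,3,5-trione
Product: 4 2-[4-(benzyloxy)phenyl]-6-methyl-4H-pyran-4-one
Conditions: TsOH·H2O (0.1 equiv), toluene, reflux, Dean–Stark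
Reagents that add atoms: none
Why: Acid-catalysed cyclodehydration of a 1,3,5-triketone to a 4-pyranone; only one pyranone is possible. A sulfonic acid in toluene is used in place of concentrated H2SO4 so that the benzyl ether survives.

Step 3
Reactants: 5 methyl 3-hydroxypropanoate
Product: 6 methyl 3-(tert-butyldimethylsilyloxy)propanoate
Conditions: TBSCl, imidazole, CH2Cl2, 0 °C to rt
Reagents that add atoms: tert-butyldimethylsilyl chloride, CC(C)(C)[Si](C)(C)Cl
Why: Standard imidazole-mediated silylation of a primary alcohol.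

Step 4
Reactants: 4 2-[4-(benzyloxy)phenyl]-6-methyl-4H-pyran-4-one; 6 methyl 3-(tert-butyldimethylsilyloxy)propanoate
Product: 7 2-[4-(benzyloxy)phenyl]-6-[4-(tert-butyldimethylsilyloxy)-2-oxobutyl]-4H-pyran-4-one
Conditions: LiN(SiMe3)2 (2.2 equiv), THF, –78 °C; then 6, –78 to –20 °C; AcOH quench
Reagents that add atoms: none
Why: Lateral (vinylogous) deprotonation of the 6-methyl group of the pyranone and crossed Claisen acylation by the ester. The second equivalent of base deprotonates the doubly activated methylene of the product, which stops double acylation and keeps the β-silyloxy ketone from eliminating.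

Step 5
Reactants: 7 2-[4-(benzyloxy)phenyl]-6-[4-(tert-butyldimethylsilyloxy)-2-oxobutyl]-4H-pyran-4-one
Product: 8 2-[4-(benzyloxy)phenyl]-6-[4-(tert-butyldimethylsilyloxy)-1-diazo-2-oxobutyl]-4H-pyran-4-one
Conditions: 4-acetamidobenzenesulfonyl azide, DBU, MeCN, 0 °C
Reagents that add atoms: 4-acetamidobenzenesulfonyl azide, CC(=O)Nc1ccc(cc1)S(=O)(=O)N=[N+]=[N-]
Why: Regitz diazo transfer to the methylene activated by the ketone and, through the ring, by the pyranone carbonyl (comparable to an electron-poor benzyl ketone). The other CH2 next to the ketone is far less acidic and is left alone at 0 °C.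

Step 6
Reactants: 9 acetylene
Product: 12 triisopropylsilyloxyethyne, via lithium acetylide 10 (not isolated), via lithium ethynolate 11 (not isolated)
Conditions: n-BuLi, THF, –78 °C; t-BuOOLi (from t-BuOOH and LiN(SiMe3)2), –78 to 0 °C; i-Pr3SiOTf, –78 to 0 °C; pentane extraction, distillation
Reagents that add atoms: tert-butyl hydroperoxide, CC(C)(C)OO; triisopropylsilyl trifluoromethanesulfonate, CC(C)[Si](OS(=O)(=O)C(F)(F)F)(C(C)C)C(C)C
Why: Oxidation of a lithium acetylide by lithium tert-butyl peroxide (electrophilic oxygen transfer) gives the ynolate, and the bulky silyl triflate silylates it on oxygen. This is the standard entry to 1-siloxy-1-alkynes from terminal alkynes, applied here to the monolithium salt of acetylene.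

Step 7
Reactants: 8 2-[4-(benzyloxy)phenyl]-6-[4-(tert-butyldimethylsilyloxy)-1-diazo-2-oxobutyl]-4H-pyran-4-one; 12 triisopropylsilyloxyethyne (2.5 equiv)
Product: 17 2-[4-(benzyloxy)phenyl]-8-[2-(tert-butyldimethylsilyloxy)ethyl]-5-hydroxy-7-(triisopropylsilyloxy)-4H-chromen-4-one, via pyranonyl ketene 13 (not isolated), via siloxycyclobutenone 14 (not isolated), via dienylketene 15 (not isolated), via cyclohexadienone 16 (not isolated)
Conditions: hν (390–420 nm LEDs), degassed ClCH2CH2Cl (0.02 M), rt; then 80 °C
Reagents that add atoms: none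
Why: Long-wavelength light excites only the diazo ketone chromophore of 8; loss of N2 and Wolff rearrangement move the CH2CH2OTBS group (C3) from the carbonyl carbon to the carbene carbon (C8f) and give ketene 13, whose carbonyl carbon is the future C5f. The nucleophilic CH carbon of 12 adds to that carbonyl carbon and the oxygen-bearing carbon bonds to C8f, a polarity-controlled [2+2] cycloaddition that gives cyclobutenone 14 (C5f–C6f and C7f–C8f) with the silyloxy group next to C8f. At 80 °C 14 opens by a reversible conrotatory 4π electrocyclic reaction to dienylketene 15; the isomer with the pyranonyl group turned away from the ketene can only return to 14, so the material funnels through the reactive isomer. Ring D is then closed by a thermal disrotatory 6π electrocyclisation of the ketene carbon onto C5 of the pyranone, forming C5f–C4af and dienone 16, which tautomerises to the chelated phenol 17. The closest known reaction type is the Danheiser benzannulation in its photochemical Wolff form, in which aryl and heteroaryl diazo ketones and siloxyalkynes give siloxy-substituted phenols by the same sequence. No stereocentre is formed. The step needs chemoselectivity of the carbene (its carbon has no adjacent C–H, so no 1,2-hydride shift competes with the Wolff shift), regioselectivity of the cycloaddition (set by the polarity of ketene and ynol ether) and a single site of closure (the pyranone offers only C5–H). The three oxygens of ring D come out distinct: free O5f, silylated O7f and ring oxygen O1f.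

Step 8
Reactants: 17 2-[4-(benzyloxy)phenyl]-8-[2-(tert-butyldimethylsilyloxy)ethyl]-5-hydroxy-7-(triisopropylsilyloxy)-4H-chromen-4-one
Product: 18 2-[4-(benzyloxy)phenyl]-5-hydroxy-8-(2-hydroxyethyl)-7-(triisopropylsilyloxy)-4H-chromen-4-one
Conditions: CSA (0.1 equiv), MeOH/CH2Cl2, 0 °C
Reagents that add atoms: none
Why: Acid-catalysed methanolysis removes the primary alkyl TBS ether. Aryl silyl ethers are slow to cleave under acid, and the hindered TIPS ether on O7f in particular, so it should stay.

Step 9
Reactants: 18 2-[4-(benzyloxy)phenyl]-5-hydroxy-8-(2-hydroxyethyl)-7-(triisopropylsilyloxy)-4H-chromen-4-one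
Product: 20 {2-[4-(benzyloxy)phenyl]-5-hydroxy-4-oxo-7-(triisopropylsilyloxy)-4H-chromen-8-yl}acetic acid, via arylacetaldehyde 19 (not isolated)
Conditions: Dess–Martin periodinane, NaHCO3, CH2Cl2, 0 °C to rt; then NaClO2, NaH2PO4, 2-methyl-2-butene, t-BuOH/THF/H2O, 0 °C
Reagents that add atoms: sodium chlorite, [Na+].[O-]Cl=O
Why: Dess–Martin oxidation to the sensitive arylacetaldehyde, then Pinnick oxidation of the crude aldehyde. The alkene scavenger removes HOCl before it can chlorinate the electron-rich C6f, and the chelated 5f-OH is a poor substrate for both oxidants.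

Step 10
Reactants: 20 {2-[4-(benzyloxy)phenyl]-5-hydroxy-4-oxo-7-(triisopropylsilyloxy)-4H-chromen-8-yl}acetic acid; 21 1,3,5-tris(benzyloxy)benzene (1.5 equiv)
Product: 23 2-{2-[4-(benzyloxy)phenyl]-5-hydroxy-4-oxo-7-(triisopropylsilyloxy)-4H-chromen-8-yl}-1-[2,4,6-tris(benzyloxy)phenyl]ethan-1-one, via acyl trifluoroacetate 22 (not isolated)
Conditions: (CF3CO)2O, H3PO4 (cat.), CH2Cl2, 0 °C to rt; then MeOH, aq NaHCO3
Reagents that add atoms: none
Why: Friedel–Crafts acylation of a phloroglucinol triether by the mixed trifluoroacetic anhydride, which needs no metal Lewis acid and so spares the aryl silyl ether. The arene is symmetric, so only one ketone can form. Any trifluoroacetate on the chelated 5f-OH is cleaved in the work-up.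

Step 11
Reactants: 23 2-{2-[4-(benzyloxy)phenyl]-5-hydroxy-4-oxo-7-(triisopropylsilyloxy)-4H-chromen-8-yl}-1-[2,4,6-tris(benzyloxy)phenyl]ethan-1-one; 24 4-(benzyloxy)benzaldehyde
Product: 25 (2E)-3-[4-(benzyloxy)phenyl]-2-{2-[4-(benzyloxy)phenyl]-5-hydroxy-4-oxo-7-(triisopropylsilyloxy)-4H-chromen-8-yl}-1-[2,4,6-tris(benzyloxy)phenyl]prop-2-en-1-one
Conditions: piperidine, AcOH, toluene, 4 Å MS, 90 °C
Reagents that add atoms: none
Why: Knoevenagel-type aldol condensation of a deoxybenzoin with an aromatic aldehyde via the piperidinium ion of 24. It should give the (E)-enone, with ring B trans to the carbonyl carbon as in ordinary chalcones. Ring A carries no free ortho hydroxyl, so the enone cannot cyclise as a racemate at this stage.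

Step 12
Reactants: 25 (2E)-3-[4-(benzyloxy)phenyl]-2-{2-[4-(benzyloxy)phenyl]-5-hydroxy-4-oxo-7-(triisopropylsilyloxy)-4H-chromen-8-yl}-1-[2,4,6-tris(benzyloxy)phenyl]prop-2-en-1-one
Product: 26 (2E)-1-[2,4-bis(benzyloxy)-6-hydroxyphenyl]-3-[4-(benzyloxy)phenyl]-2-{2-[4-(benzyloxy)phenyl]-5-hydroxy-4-oxo-7-(triisopropylsilyloxy)-4H-chromen-8-yl}prop-2-en-1-one
Conditions: BCl3 (2.2 equiv), CH2Cl2, –78 °C; MeOH, then aq NaHCO3 below 0 °C
Reagents that add atoms: none
Why: Chelation-controlled debenzylation: boron bound to the ketone oxygen activates only an ortho benzyl ether, and the resulting boron chelate deactivates the second ortho ether and keeps the phenol oxygen from adding to the enone. One equivalent is taken up by the 5f-OH/C4f=O site. The two ortho ethers are equivalent, so a single product is expected.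

Step 13
Reactants: 26 (2E)-1-[2,4-bis(benzyloxy)-6-hydroxyphenyl]-3-[4-(benzyloxy)phenyl]-2-{2-[4-(benzyloxy)phenyl]-5-hydroxy-4-oxo-7-(triisopropylsilyloxy)-4H-chromen-8-yl}prop-2-en-1-one
Product: 27 (2R,3S)-5,7-bis(benzyloxy)-2-[4-(benzyloxy)phenyl]-3-{2-[4-(benzyloxy)phenyl]-5-hydroxy-4-oxo-7-(triisopropylsilyloxy)-4H-chromen-8-yl}chroman-4-one
Conditions: N'-[3,5-bis(trifluoromethyl)phenyl]thiourea of 9-amino(9-deoxy)-epi-quinine or of 9-amino(9-deoxy)-epi-quinidine (10 mol %; the pseudoenantiomer that gives the 2R,3S flavanone), toluene, –20 °C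
Reagents that add atoms: none
Why: Proposed new method: the quinuclidine nitrogen of the bifunctional cinchona thiourea should deprotonate the chelated 2'-hydroxyl while the thiourea binds the enone carbonyl, so the phenoxide adds to one face of C2 in a 6-endo-trig oxa-Michael closure that sets C2 (R); C3 is set by protonation of the ring enol and settles, by catalyst-mediated enolisation that does not touch C2, in the trans diequatorial arrangement (3S); the closest known reactions are organocatalytic asymmetric oxa-Michael cyclisations of 2'-hydroxychalcones and their α-alkoxycarbonyl derivatives to flavanones, not yet shown for an α-aryl chalcone; the sense of induction has to be assigned, and this settles the choice of pseudoenantiomer.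

Step 14
Reactants: 27 (2R,3S)-5,7-bis(benzyloxy)-2-[4-(benzyloxy)phenyl]-3-{2-[4-(benzyloxy)phenyl]-5-hydroxy-4-oxo-7-(triisopropylsilyloxy)-4H-chromen-8-yl}chroman-4-one
Product: 28 (2R,3S)-5,7-bis(benzyloxy)-2-[4-(benzyloxy)phenyl]-3-{2-[4-(benzyloxy)phenyl]-5,7-dihydroxy-4-oxo-4H-chromen-8-yl}chroman-4-one
Conditions: Bu4NF, AcOH (1.5 equiv per fluoride), THF, 0 °C
Reagents that add atoms: none
Why: Fluoride cleavage of an aryl silyl ether, which is fast because phenoxide is a good leaving group. The acetic acid buffer keeps the medium from becoming basic enough to epimerise C3 or open ring C.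

Step 15
Reactants: 28 (2R,3S)-5,7-bis(benzyloxy)-2-[4-(benzyloxy)phenyl]-3-{2-[4-(benzyloxy)phenyl]-5,7-dihydroxy-4-oxo-4H-chromen-8-yl}chroman-4-one
Product: 29 (2R,3S)-5,7-bis(benzyloxy)-2-[4-(benzyloxy)phenyl]-3-{2-[4-(benzyloxy)phenyl]-5-hydroxy-4-oxo-7-(sulfooxy)-4H-chromen-8-yl}chroman-4-one
Conditions: SO3·pyridine (3 equiv), pyridine/DMF, rt; aq NaHCO3 (sodium salt)
Reagents that add atoms: sulfur trioxide–pyridine complex, [O-]S(=O)(=O)[n+]1ccccc1
Why: O-Sulfation of a phenol with an amine–SO3 complex. O7f is the only free phenol that is not hydrogen-bonded to a carbonyl group, and the chelated 5f-OH does not react under these mild conditions. Pyridine is too weak a base to open ring C at room temperature.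

Step 16
Reactants: 29 (2R,3S)-5,7-bis(benzyloxy)-2-[4-(benzyloxy)phenyl]-3-{2-[4-(benzyloxy)phenyl]-5-hydroxy-4-oxo-7-(sulfooxy)-4H-chromen-8-yl}chroman-4-one
Product: 30 (2R,3S)-5,7-dihydroxy-2-(4-hydroxyphenyl)-3-[5-hydroxy-2-(4-hydroxyphenyl)-4-oxo-7-(sulfooxy)-4H-chromen-8-yl]chroman-4-one
Conditions: H2 (1 atm), Pd/C, THF/MeOH, rt (on the sodium salt); sulfonic acid resin (H+ form), 0 °C, for the free acid
Reagents that add atoms: none
Why: Hydrogenolysis of four aryl benzyl ethers over palladium on carbon under neutral conditions. The aryl sulfate anion, the flavone C2f=C3f bond and the O1–C2 bond are not expected to be reduced at 1 atm, and C2 and C3 are not exposed to acid or base. The sodium salt is used because pyridine would inhibit the catalyst.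

## Compound list

1 | acetylacetone (pentane-2,4-dione) | CC(=O)CC(C)=O | starting material
2 | methyl 4-(benzyloxy)benzoate | COC(=O)c1ccc(OCc2ccccc2)cc1 | starting material
3 | 1-[4-(benzyloxy)phenyl]hexane-1,3,5-trione | CC(=O)CC(=O)CC(=O)c1ccc(OCc2ccccc2)cc1 | intermediate
4 | 2-[4-(benzyloxy)phenyl]-6-methyl-4H-pyran-4-one | Cc1cc(=O)cc(-c2ccc(OCc3ccccc3)cc2)o1 | intermediate
5 | methyl 3-hydroxypropanoate | COC(=O)CCO | starting material
6 | methyl 3-(tert-butyldimethylsilyloxy)propanoate | COC(=O)CCO[Si](C)(C)C(C)(C)C | intermediate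
7 | 2-[4-(benzyloxy)phenyl]-6-[4-(tert-butyldimethylsilyloxy)-2-oxobutyl]-4H-pyran-4-one | O=c1cc(-c2ccc(OCc3ccccc3)cc2)oc(CC(=O)CCO[Si](C)(C)C(C)(C)C)c1 | intermediate
8 | 2-[4-(benzyloxy)phenyl]-6-[4-(tert-butyldimethylsilyloxy)-1-diazo-2-oxobutyl]-4H-pyran-4-one | O=c1cc(-c2ccc(OCc3ccccc3)cc2)oc(C(=[N+]=[N-])C(=O)CCO[Si](C)(C)C(C)(C)C)c1 | intermediate
9 | acetylene (ethyne) | C#C | starting material
10 | lithium acetylide | [Li+].[C-]#C | intermediate (not isolated)
11 | lithium ethynolate | [Li+].[O-]C#C | intermediate (not isolated)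
12 | triisopropylsilyloxyethyne | C#CO[Si](C(C)C)(C(C)C)C(C)C | intermediate
13 | 2-{6-[4-(benzyloxy)phenyl]-4-oxo-4H-pyran-2-yl}-4-(tert-butyldimethylsilyloxy)but-1-en-1-one (ketene) | O=C=C(CCO[Si](C)(C)C(C)(C)C)c1cc(=O)cc(-c2ccc(OCc3ccccc3)cc2)o1 | intermediate (not isolated)
14 | 4-{6-[4-(benzyloxy)phenyl]-4-oxo-4H-pyran-2-yl}-4-[2-(tert-butyldimethylsilyloxy)ethyl]-3-(triisopropylsilyloxy)cyclobut-2-en-1-one (racemic) | O=C1C=C(O[Si](C(C)C)(C(C)C)C(C)C)C1(CCO[Si](C)(C)C(C)(C)C)c1cc(=O)cc(-c2ccc(OCc3ccccc3)cc2)o1 | intermediate (not isolated)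
15 | (3E)-4-{6-[4-(benzyloxy)phenyl]-4-oxo-4H-pyran-2-yl}-6-(tert-butyldimethylsilyloxy)-3-(triisopropylsilyloxy)hexa-1,3-dien-1-one (dienylketene) | O=C=C/C(O[Si](C(C)C)(C(C)C)C(C)C)=C(/CCO[Si](C)(C)C(C)(C)C)c1cc(=O)cc(-c2ccc(OCc3ccccc3)cc2)o1 | intermediate (not isolated)
16 | 2-[4-(benzyloxy)phenyl]-8-[2-(tert-butyldimethylsilyloxy)ethyl]-7-(triisopropylsilyloxy)-4aH-chromene-4,5-dione (keto tautomer of 17) | O=C1C=C(O[Si](C(C)C)(C(C)C)C(C)C)C(CCO[Si](C)(C)C(C)(C)C)=C2OC(c3ccc(OCc4ccccc4)cc3)=CC(=O)C12 | intermediate (not isolated)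
17 | 2-[4-(benzyloxy)phenyl]-8-[2-(tert-butyldimethylsilyloxy)ethyl]-5-hydroxy-7-(triisopropylsilyloxy)-4H-chromen-4-one | O=c1cc(-c2ccc(OCc3ccccc3)cc2)oc2c(CCO[Si](C)(C)C(C)(C)C)c(O[Si](C(C)C)(C(C)C)C(C)C)cc(O)c12 | intermediate
18 | 2-[4-(benzyloxy)phenyl]-5-hydroxy-8-(2-hydroxyethyl)-7-(triisopropylsilyloxy)-4H-chromen-4-one | O=c1cc(-c2ccc(OCc3ccccc3)cc2)oc2c(CCO)c(O[Si](C(C)C)(C(C)C)C(C)C)cc(O)c12 | intermediate
19 | {2-[4-(benzyloxy)phenyl]-5-hydroxy-4-oxo-7-(triisopropylsilyloxy)-4H-chromen-8-yl}acetaldehyde | O=CCc1c(O[Si](C(C)C)(C(C)C)C(C)C)cc(O)c2c(=O)cc(-c3ccc(OCc4ccccc4)cc3)oc12 | intermediate (not isolated)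
20 | {2-[4-(benzyloxy)phenyl]-5-hydroxy-4-oxo-7-(triisopropylsilyloxy)-4H-chromen-8-yl}acetic acid | OC(=O)Cc1c(O[Si](C(C)C)(C(C)C)C(C)C)cc(O)c2c(=O)cc(-c3ccc(OCc4ccccc4)cc3)oc12 | intermediate
21 | 1,3,5-tris(benzyloxy)benzene | c1ccc(COc2cc(OCc3ccccc3)cc(OCc3ccccc3)c2)cc1 | starting material
22 | {2-[4-(benzyloxy)phenyl]-5-hydroxy-4-oxo-7-(triisopropylsilyloxy)-4H-chromen-8-yl}acetic trifluoroacetic anhydride | O=C(Cc1c(O[Si](C(C)C)(C(C)C)C(C)C)cc(O)c2c(=O)cc(-c3ccc(OCc4ccccc4)cc3)oc12)OC(=O)C(F)(F)F | intermediate (not isolated)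
23 | 2-{2-[4-(benzyloxy)phenyl]-5-hydroxy-4-oxo-7-(triisopropylsilyloxy)-4H-chromen-8-yl}-1-[2,4,6-tris(benzyloxy)phenyl]ethan-1-one | O=C(Cc1c(O[Si](C(C)C)(C(C)C)C(C)C)cc(O)c2c(=O)cc(-c3ccc(OCc4ccccc4)cc3)oc12)c1c(OCc2ccccc2)cc(OCc2ccccc2)cc1OCc1ccccc1 | intermediate
24 | 4-(benzyloxy)benzaldehyde | O=Cc1ccc(OCc2ccccc2)cc1 | starting material
25 | (2E)-3-[4-(benzyloxy)phenyl]-2-{2-[4-(benzyloxy)phenyl]-5-hydroxy-4-oxo-7-(triisopropylsilyloxy)-4H-chromen-8-yl}-1-[2,4,6-tris(benzyloxy)phenyl]prop-2-en-1-one | O=C(c1c(OCc2ccccc2)cc(OCc2ccccc2)cc1OCc1ccccc1)/C(=C/c1ccc(OCc2ccccc2)cc1)c1c(O[Si](C(C)C)(C(C)C)C(C)C)cc(O)c2c(=O)cc(-c3ccc(OCc4ccccc4)cc3)oc12 | intermediate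
26 | (2E)-1-[2,4-bis(benzyloxy)-6-hydroxyphenyl]-3-[4-(benzyloxy)phenyl]-2-{2-[4-(benzyloxy)phenyl]-5-hydroxy-4-oxo-7-(triisopropylsilyloxy)-4H-chromen-8-yl}prop-2-en-1-one | O=C(c1c(O)cc(OCc2ccccc2)cc1OCc1ccccc1)/C(=C/c1ccc(OCc2ccccc2)cc1)c1c(O[Si](C(C)C)(C(C)C)C(C)C)cc(O)c2c(=O)cc(-c3ccc(OCc4ccccc4)cc3)oc12 | intermediate
27 | (2R,3S)-5,7-bis(benzyloxy)-2-[4-(benzyloxy)phenyl]-3-{2-[4-(benzyloxy)phenyl]-5-hydroxy-4-oxo-7-(triisopropylsilyloxy)-4H-chromen-8-yl}chroman-4-one | O=C1c2c(OCc3ccccc3)cc(OCc3ccccc3)cc2O[C@@H](c2ccc(OCc3ccccc3)cc2)[C@@H]1c1c(O[Si](C(C)C)(C(C)C)C(C)C)cc(O)c2c(=O)cc(-c3ccc(OCc4ccccc4)cc3)oc12 | intermediate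
28 | (2R,3S)-5,7-bis(benzyloxy)-2-[4-(benzyloxy)phenyl]-3-{2-[4-(benzyloxy)phenyl]-5,7-dihydroxy-4-oxo-4H-chromen-8-yl}chroman-4-one | O=C1c2c(OCc3ccccc3)cc(OCc3ccccc3)cc2O[C@@H](c2ccc(OCc3ccccc3)cc2)[C@@H]1c1c(O)cc(O)c2c(=O)cc(-c3ccc(OCc4ccccc4)cc3)oc12 | intermediate
29 | (2R,3S)-5,7-bis(benzyloxy)-2-[4-(benzyloxy)phenyl]-3-{2-[4-(benzyloxy)phenyl]-5-hydroxy-4-oxo-7-(sulfooxy)-4H-chromen-8-yl}chroman-4-one (handled as sodium salt) | O=C1c2c(OCc3ccccc3)cc(OCc3ccccc3)cc2O[C@@H](c2ccc(OCc3ccccc3)cc2)[C@@H]1c1c(OS(=O)(=O)O)cc(O)c2c(=O)cc(-c3ccc(OCc4ccccc4)cc3)oc12 | intermediate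
30 | (2R,3S)-5,7-dihydroxy-2-(4-hydroxyphenyl)-3-[5-hydroxy-2-(4-hydroxyphenyl)-4-oxo-7-(sulfooxy)-4H-chromen-8-yl]chroman-4-one | O=C1c2c(O)cc(O)cc2O[C@@H](c2ccc(O)cc2)[C@@H]1c1c(OS(=O)(=O)O)cc(O)c2c(=O)cc(-c3ccc(O)cc3)oc12 | target

## Step count and least certain steps

Total: 16 steps. Longest linear sequence: 14 steps (steps 1, 2, 4, 5 and 7 to 16).

**Step 13 (proposed new method).** The likely failure is poor facial selectivity in the C–O bond formation. A weakly activated, trisubstituted enone may cyclise through an uncatalysed or loosely bound pathway, and reversible ring opening at longer reaction times may erode the enantiomeric purity. Fallback with known chemistry, from 26: close ring C without stereocontrol using piperidine (0.2 equiv) in ethanol–THF at room temperature, the classical base-mediated cyclisation of 2'-hydroxychalcones. This gives the racemic trans compound, that is 27 together with its enantiomer (2S,3R)-5,7-bis(benzyloxy)-2-[4-(benzyloxy)phenyl]-3-{2-[4-(benzyloxy)phenyl]-5-hydroxy-4-oxo-7-(triisopropylsilyloxy)-4H-chromen-8-yl}chroman-4-one F1. The two are separated by preparative chromatography on amylose tris(3,5-dimethylphenylcarbamate). The route is rejoined at 27, and F1 is racemised with DBU through ring opening and reclosure and then recycled.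

**Step 7 (key step).** The likely failures are diversion of the photochemically formed carbene (cyclopropenation of the electron-rich alkyne, or photoreactions of the pyranone that compete for light) and slow cycloaddition of the hindered disubstituted ketene, which leaves time for ketene dimerisation. Fallback, from 4, which makes the same ketene without light:
- Alkylate the lateral lithium dienolate of 4 (LiN(SiMe3)2, THF, –78 °C) with tert-butyl(2-iodoethoxy)dimethylsilane to give 2-[4-(benzyloxy)phenyl]-6-[3-(tert-butyldimethylsilyloxy)propyl]-4H-pyran-4-one F2.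
- Deprotonate again at the same carbon and carboxylate with CO2 to give 2-{6-[4-(benzyloxy)phenyl]-4-oxo-4H-pyran-2-yl}-4-(tert-butyldimethylsilyloxy)butanoic acid F3, kept cold because it is a vinylogous β-keto acid.
- Convert F3 with 1-chloro-N,N,2-trimethylprop-1-en-1-amine at 0 °C into 2-{6-[4-(benzyloxy)phenyl]-4-oxo-4H-pyran-2-yl}-4-(tert-butyldimethylsilyloxy)butanoyl chloride F4.
- Add F4 to Et3N and 12 in ClCH2CH2Cl. Dehydrochlorination gives ketene 13 in the dark, and the sequence continues through 14 on heating to rejoin the route at 17.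

**Step 6.** The likely failures are disproportionation of monolithium acetylide before it is oxidised, silylation on carbon instead of oxygen, and loss of the small siloxyalkyne by volatility or isomerisation to the silylketene during isolation. Fallback, from 8, with a C-silylated alkyne:
- Take ethynyltrimethylsilane F5 through the same lithiation, peroxide oxidation and silylation to triisopropyl{[(trimethylsilyl)ethynyl]oxy}silane F6.
- Use F6 in place of 12 in the benzannulation with 8 to give 2-[4-(benzyloxy)phenyl]-8-[2-(tert-butyldimethylsilyloxy)ethyl]-5-hydroxy-7-(triisopropylsilyloxy)-6-(trimethylsilyl)-4H-chromen-4-one F7.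
- Remove the aryl silicon group by ipso-protodesilylation with CF3CO2H in CH2Cl2 at 0 °C to rejoin the route at 17.

**Step 10.** The likely failures are lactonisation of the activated acid onto O7f with loss of the silyl group, and slow acylation by a mixed anhydride flanked by two ortho substituents. Fallback, from 19, which forms the C4–C4a bond by carbonyl addition:
- Brominate 21 with N-bromosuccinimide to 2-bromo-1,3,5-tris(benzyloxy)benzene F8.
- Carry out bromine–lithium exchange on F8 (n-BuLi, THF, –78 °C) and transmetalate to anhydrous CeCl3.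
- Add the organocerium reagent (3 equiv, one consumed by the 5f-OH) to aldehyde 19 to give 2-{2-[4-(benzyloxy)phenyl]-5-hydroxy-4-oxo-7-(triisopropylsilyloxy)-4H-chromen-8-yl}-1-[2,4,6-tris(benzyloxy)phenyl]ethan-1-ol F9.
- Oxidise F9 with Dess–Martin periodinane to rejoin the route at 23.

**Step 11.** The likely failures are lack of condensation at a methylene flanked by two di-ortho-substituted aryl groups, and loss of the O7f silyl group on prolonged heating with the amine. Fallback, from 23, in two stages:
- Form the lithium enolate of 23 (LiN(SiMe3)2, 2.2 equiv, THF, –78 °C) and add it to 24 to give the aldol 3-[4-(benzyloxy)phenyl]-2-{2-[4-(benzyloxy)phenyl]-5-hydroxy-4-oxo-7-(triisopropylsilyloxy)-4H-chromen-8-yl}-3-hydroxy-1-[2,4,6-tris(benzyloxy)phenyl]propan-1-one F10.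
- Dehydrate F10 with TsOH (cat.) in toluene at 40 °C, by ionisation of the 4-alkoxybenzylic alcohol, to rejoin the route at 25.

## Further compounds

F1 | step 13 | (2S,3R)-5,7-bis(benzyloxy)-2-[4-(benzyloxy)phenyl]-3-{2-[4-(benzyloxy)phenyl]-5-hydroxy-4-oxo-7-(triisopropylsilyloxy)-4H-chromen-8-yl}chroman-4-one | O=C1c2c(OCc3ccccc3)cc(OCc3ccccc3)cc2O[C@H](c2ccc(OCc3ccccc3)cc2)[C@H]1c1c(O[Si](C(C)C)(C(C)C)C(C)C)cc(O)c2c(=O)cc(-c3ccc(OCc4ccccc4)cc3)oc12
F2 | step 7 | 2-[4-(benzyloxy)phenyl]-6-[3-(tert-butyldimethylsilyloxy)propyl]-4H-pyran-4-one | O=c1cc(-c2ccc(OCc3ccccc3)cc2)oc(CCCO[Si](C)(C)C(C)(C)C)c1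
F3 | step 7 | 2-{6-[4-(benzyloxy)phenyl]-4-oxo-4H-pyran-2-yl}-4-(tert-butyldimethylsilyloxy)butanoic acid | O=c1cc(-c2ccc(OCc3ccccc3)cc2)oc(C(CCO[Si](C)(C)C(C)(C)C)C(=O)O)c1
F4 | step 7 | 2-{6-[4-(benzyloxy)phenyl]-4-oxo-4H-pyran-2-yl}-4-(tert-butyldimethylsilyloxy)butanoyl chloride | O=c1cc(-c2ccc(OCc3ccccc3)cc2)oc(C(CCO[Si](C)(C)C(C)(C)C)C(=O)Cl)c1
F5 | step 6 | ethynyltrimethylsilane | C#C[Si](C)(C)C
F6 | step 6 | triisopropyl{[(trimethylsilyl)ethynyl]oxy}silane | C[Si](C)(C)C#CO[Si](C(C)C)(C(C)C)C(C)C
F7 | step 6 | 2-[4-(benzyloxy)phenyl]-8-[2-(tert-butyldimethylsilyloxy)ethyl]-5-hydroxy-7-(triisopropylsilyloxy)-6-(trimethylsilyl)-4H-chromen-4-one | O=c1cc(-c2ccc(OCc3ccccc3)cc2)oc2c(CCO[Si](C)(C)C(C)(C)C)c(O[Si](C(C)C)(C(C)C)C(C)C)c([Si](C)(C)C)c(O)c12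
F8 | step 10 | 2-bromo-1,3,5-tris(benzyloxy)benzene | Brc1c(OCc2ccccc2)cc(OCc2ccccc2)cc1OCc1ccccc1
F9 | step 10 | 2-{2-[4-(benzyloxy)phenyl]-5-hydroxy-4-oxo-7-(triisopropylsilyloxy)-4H-chromen-8-yl}-1-[2,4,6-tris(benzyloxy)phenyl]ethan-1-ol | OC(Cc1c(O[Si](C(C)C)(C(C)C)C(C)C)cc(O)c2c(=O)cc(-c3ccc(OCc4ccccc4)cc3)oc12)c1c(OCc2ccccc2)cc(OCc2ccccc2)cc1OCc1ccccc1
F10 | step 11 | 3-[4-(benzyloxy)phenyl]-2-{2-[4-(benzyloxy)phenyl]-5-hydroxy-4-oxo-7-(triisopropylsilyloxy)-4H-chromen-8-yl}-3-hydroxy-1-[2,4,6-tris(benzyloxy)phenyl]propan-1-one | O=C(c1c(OCc2ccccc2)cc(OCc2ccccc2)cc1OCc1ccccc1)C(C(O)c1ccc(OCc2ccccc2)cc1)c1c(O[Si](C(C)C)(C(C)C)C(C)C)cc(O)c2c(=O)cc(-c3ccc(OCc4ccccc4)cc3)oc12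
A1 | alternative 1 | 1-[4-(benzyloxy)-2-fluoro-6-(triisopropylsilyloxy)phenyl]-2-diazoethan-1-one | [N-]=[N+]=CC(=O)c1c(F)cc(OCc2ccccc2)cc1O[Si](C(C)C)(C(C)C)C(C)C
A2 | alternative 1 | [3,5-bis(methoxymethoxy)phenoxy]triisopropylsilane | COCOc1cc(OCOC)cc(O[Si](C(C)C)(C(C)C)C(C)C)c1
A3 | alternative 1 | (2S,3R)-1-[4-(benzyloxy)-2-fluoro-6-(triisopropylsilyloxy)phenyl]-3-[4-(benzyloxy)phenyl]-2-[2,6-bis(methoxymethoxy)-4-(triisopropylsilyloxy)phenyl]-3-hydroxypropan-1-one | O[C@@H](c1ccc(OCc2ccccc2)cc1)[C@@H](C(=O)c1c(F)cc(OCc2ccccc2)cc1O[Si](C(C)C)(C(C)C)C(C)C)c1c(OCOC)cc(O[Si](C(C)C)(C(C)C)C(C)C)cc1OCOC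
A4 | alternative 2 | 1-{2,4-bis(benzyloxy)-6-[(4-hydroxybenzyl)oxy]phenyl}-2-{5-(benzyloxy)-2-[4-(benzyloxy)phenyl]-4-oxo-7-[(2,2,2-trichloroethoxy)sulfonyloxy]-4H-chromen-8-yl}ethan-1-one | O=C(Cc1c(OS(=O)(=O)OCC(Cl)(Cl)Cl)cc(OCc2ccccc2)c2c(=O)cc(-c3ccc(OCc4ccccc4)cc3)oc12)c1c(OCc2ccccc2)cc(OCc2ccccc2)cc1OCc1ccc(O)cc1
A5 | alternative 2 | (2R,3S)-5,7-bis(benzyloxy)-3-{5-(benzyloxy)-2-[4-(benzyloxy)phenyl]-4-oxo-7-[(2,2,2-trichloroethoxy)sulfonyloxy]-4H-chromen-8-yl}-2-(4-hydroxyphenyl)chroman-4-one | O=C1c2c(OCc3ccccc3)cc(OCc3ccccc3)cc2O[C@@H](c2ccc(O)cc2)[C@@H]1c1c(OS(=O)(=O)OCC(Cl)(Cl)Cl)cc(OCc2ccccc2)c2c(=O)cc(-c3ccc(OCc4ccccc4)cc3)oc12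
A6 | alternative 3 | 5-(benzyloxy)-2-[4-(benzyloxy)phenyl]-7-(methoxymethoxy)-8-[(E)-2-(4,4,5,5-tetramethyl-1,3,2-dioxaborolan-2-yl)ethenyl]-4H-chromen-4-one | CC1(C)OB(/C=C/c2c(OCOC)cc(OCc3ccccc3)c3c(=O)cc(-c4ccc(OCc5ccccc5)cc4)oc23)OC1(C)C
A7 | alternative 3 | 4-(benzyloxy)phenyllithium | [Li]c1ccc(OCc2ccccc2)cc1
A8 | alternative 3 | 2,4-bis(benzyloxy)-6-fluorobenzoyl chloride | O=C(Cl)c1c(F)cc(OCc2ccccc2)cc1OCc1ccccc1
A9 | alternative 3 | (2R,3R)-1-[2,4-bis(benzyloxy)-6-fluorophenyl]-3-[4-(benzyloxy)phenyl]-2-{5-(benzyloxy)-2-[4-(benzyloxy)phenyl]-7-(methoxymethoxy)-4-oxo-4H-chromen-8-yl}-3-(4,4,5,5-tetramethyl-1,3,2-dioxaborolan-2-yl)propan-1-one | CC1(C)OB(OC1(C)C)[C@@H](c1ccc(OCc2ccccc2)cc1)[C@@H](C(=O)c1c(F)cc(OCc2ccccc2)cc1OCc1ccccc1)c1c(OCOC)cc(OCc2ccccc2)c2c(=O)cc(-c3ccc(OCc4ccccc4)cc3)oc12
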